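**Strategy.** Ring B (eudesmane numbering) is read as an η3-cyclohexenylpalladium retron: the C5=C6 alkene with its allylic C7 side chain, next to quaternary C10. Everything rests on cutting C5–C10 and C8–C9 (and C7–C11) back to an acyclic (Z)-dienyl triflate carrying the C3 angelate, the C4 silyloxy carbinol and an isopropenyl terminus. One palladium cascade then closes ring A (alkenyl–Pd onto the C10=C9 alkene), closes ring B (the β-hydrogen-free neopentyl C9–Pd onto diene carbon C8) and lets a phosphonoacetate anion capture the C5–C7 allyl at C7, setting C10 and C7. The C3/C4 stereocentres come from an asymmetric epoxidation and an inverting epoxide opening by angelic acid.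

Key step: step 10

Remark on the chemistry: eudesmane numbering is used (ring A = C1–C5 and C10, ring B = C5–C10, C14 on C10, C15 on C4, C11–C13 the acrylate); (R)-BINAP is assumed to be the ligand enantiomer matched with the C3/C4 stereocentres for the desired C10 configuration, and its antipode would be used otherwise.

**Step 1**
Reactants: 1 ethyl 4-methylpent-4-enoate; 2 ethyl 2-(triphenylphosphoranylidene)propanoate
Product: 4 ethyl (2E)-2,6-dimethylhepta-2,6-dienoate, via 4-methylpent-4-enal 3 (not isolated)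
Conditions: i-Bu2AlH (1.05 equiv), CH2Cl2, −78 °C; then 2, −78 °C → rt
Reagents that add atoms: none
Why: Partial ester reduction stops at the aluminium hemiacetal, which releases the aldehyde on warming for a Wittig olefination with the stabilized α-branched ylide, expected to give the (E)-trisubstituted enoate.

**Step 2**
Reactants: 4 ethyl (2E)-2,6-dimethylhepta-2,6-dienoate
Product: 5 (2E)-2,6-dimethylhepta-2,6-dien-1-ol
Conditions: i-Bu2AlH (2.2 equiv), CH2Cl2, −78 → 0 °C
Reagents that add atoms: none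
Why: 1,2-Reduction of the enoate by the aluminium hydride should give the (E)-allylic alcohol and leave both alkenes untouched.

**Step 3**
Reactants: 5 (2E)-2,6-dimethylhepta-2,6-dien-1-ol
Product: 6 [(2R,3R)-2-methyl-3-(3-methylbut-3-en-1-yl)oxiran-2-yl]methanol
Conditions: Ti(OiPr)4 (10 mol %), D-(−)-diethyl tartrate (12 mol %), t-BuOOH, 4 Å molecular sieves, CH2Cl2, −20 °C
Reagents that add atoms: tert-butyl hydroperoxide CC(C)(C)OO
Why: The Sharpless asymmetric epoxidation is directed by the allylic hydroxyl, so only the C3=C4 alkene reacts and the isopropenyl group survives; the D-(−)-tartrate should select the face that gives the (2R,3R)-epoxide, which fixes C4.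

**Step 4**
Reactants: 6 [(2R,3R)-2-methyl-3-(3-methylbut-3-en-1-yl)oxiran-2-yl]methanol; 7 angelic acid, (2Z)-2-methylbut-2-enoic acid
Product: 8 (2R,3S)-1,2-dihydroxy-2,6-dimethylhept-6-en-3-yl (2Z)-2-methylbut-2-enoate
Conditions: Ti(OiPr)4 (1.5 equiv), 7 (2 equiv), CH2Cl2, rt
Reagents that add atoms: none
Why: Titanium-assisted opening of the 2,3-epoxy alcohol by a carboxylic acid should occur at the distal carbon C3 with inversion, which sets C3, installs the angelate without acyl activation (no Z-to-E isomerization) and leaves the C4 tertiary alcohol with retention, so that anti addition across the (E)-alkene gives the cis-3,4-dioxygenation of ring A.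

**Step 5**
Reactants: 8 (2R,3S)-1,2-dihydroxy-2,6-dimethylhept-6-en-3-yl (2Z)-2-methylbut-2-enoate
Product: 9 (2S,3S)-2-hydroxy-2,6-dimethyl-1-oxohept-6-en-3-yl (2Z)-2-methylbut-2-enoate
Conditions: SO3·pyridine, DMSO, i-Pr2NEt, CH2Cl2, 0 °C
Reagents that add atoms: none
Why: The Parikh–Doering oxidation converts only the primary alcohol, since the tertiary alcohol cannot be oxidized, and its non-acidic conditions avoid glycol cleavage.

**Step 6**
Reactants: 9 (2S,3S)-2-hydroxy-2,6-dimethyl-1-oxohept-6-en-3-yl (2Z)-2-methylbut-2-enoate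
Product: 10 (2S,3S)-2,6-dimethyl-1-oxo-2-[(triethylsilyl)oxy]hept-6-en-3-yl (2Z)-2-methylbut-2-enoate
Conditions: Et3SiOTf, 2,6-lutidine, CH2Cl2, −78 → 0 °C
Reagents that add atoms: triethylsilyl trifluoromethanesulfonate CC[Si](CC)(CC)OS(=O)(=O)C(F)(F)F
Why: Silylation with a silyl triflate and a hindered pyridine base protects the hindered tertiary alcohol, and no enol ether can form because the aldehyde has no α-hydrogen (C4 is quaternary).

**Step 7**
Reactants: 10 (2S,3S)-2,6-dimethyl-1-oxo-2-[(triethylsilyl)oxy]hept-6-en-3-yl (2Z)-2-methylbut-2-enoate; 11 allyl bromide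
Product: 12 (5S,6R)-7-hydroxy-2,6-dimethyl-6-[(triethylsilyl)oxy]deca-1,9-dien-5-yl (2Z)-2-methylbut-2-enoate (both C7 epimers)
Conditions: Zn dust, THF/sat. aq. NH4Cl, 0 °C → rt
Reagents that add atoms: none
Why: The Barbier allylation with allylzinc bromide formed in the flask adds to the aldehyde in preference to the hindered conjugated ester, and the new carbinol centre needs no control because step 8 removes it.

**Step 8**
Reactants: 12 (5S,6R)-7-hydroxy-2,6-dimethyl-6-[(triethylsilyl)oxy]deca-1,9-dien-5-yl (2Z)-2-methylbut-2-enoate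
Product: 13 (5S,6S)-2,6-dimethyl-7-oxo-6-[(triethylsilyl)oxy]deca-1,9-dien-5-yl (2Z)-2-methylbut-2-enoate
Conditions: Dess–Martin periodinane, NaHCO3, CH2Cl2, 0 °C → rt
Reagents that add atoms: none
Why: The buffered Dess–Martin oxidation should give the β,γ-unsaturated ketone, and any drift of the alkene into conjugation is harmless because both isomers give the same dienolate in step 9.

**Step 9**
Reactants: 13 (5S,6S)-2,6-dimethyl-7-oxo-6-[(triethylsilyl)oxy]deca-1,9-dien-5-yl (2Z)-2-methylbut-2-enoate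
Product: 14 (5S,6S,7Z)-2,6-dimethyl-6-[(triethylsilyl)oxy]-7-{[(trifluoromethyl)sulfonyl]oxy}deca-1,7,9-trien-5-yl (2Z)-2-methylbut-2-enoate
Conditions: KN(SiMe3)2 (1.1 equiv), THF, −78 °C; then PhNTf2, −78 → 0 °C
Reagents that add atoms: N-phenylbis(trifluoromethanesulfonimide) O=S(=O)(N(c1ccccc1)S(=O)(=O)C(F)(F)F)C(F)(F)F
Why: Enol triflate formation: deprotonation at the doubly activated C6 methylene gives the dienolate, whose (Z)-geometry (oxygen cis to the vinyl group) is enforced by allylic strain against the quaternary C4, and O-triflation traps it.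

**Step 10**
Reactants: 14 (5S,6S,7Z)-2,6-dimethyl-6-[(triethylsilyl)oxy]-7-{[(trifluoromethyl)sulfonyl]oxy}deca-1,7,9-trien-5-yl (2Z)-2-methylbut-2-enoate; 15 trimethyl phosphonoacetate
Product: 16 methyl 2-(dimethoxyphosphoryl)-2-[(2R,4aS,7S,8R)-4a,8-dimethyl-7-{[(2Z)-2-methylbut-2-enoyl]oxy}-8-[(triethylsilyl)oxy]-2,3,4,4a,5,6,7,8-octahydronaphthalen-2-yl]acetate (both epimers at the phosphonate carbon)
Conditions: Pd(OAc)2 (10 mol %), (R)-BINAP (12 mol %), 15/NaH (2 equiv), THF/DMSO, 50 °C
Reagents that add atoms: none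
Why: Proposed new method: zerovalent palladium inserts into the C5–OTf bond, the cationic alkenylpalladium adds syn across the C10=C9 alkene, the resulting neopentyl C9–palladium species (no β-hydrogen, since C10 is quaternary) adds across the C7=C8 terminus of the pendant diene at C8, and the phosphonoacetate anion attacks C7 of the η3-allyl complex spanning C5–C6–C7 anti to the metal, which returns zerovalent palladium. The closest known reaction type is the Heck cyclization terminated by capture of an η3-allylpalladium with a stabilized carbanion (Heck/Tsuji–Trost domino), to which one further alkene insertion is added here. Ring A closes 6-exo-trig (bond C5–C10) and ring B 6-endo-trig (bond C8–C9), the latter expected over 5-exo attack at C7 because only attack at the diene terminus gives the stabilized η3-allyl. C10 is set in the first insertion by the chiral bisphosphine, which stays chelated on cationic palladium because triflate is the leaving group, with the C3/C4 centres as a secondary influence. C7 is set by relay from C10: the metal is delivered to the ring B face opposite the axial C10 methyl, so the nucleophile, entering anti to palladium, ends up cis to that methyl as in the target, while the C11 centre forms as a mixture that step 11 removes. The step needs the triflate cis to the vinyl group so that C8 can reach C9 (secured by the (Z)-dienolate geometry of step 9) and attack of the nucleophile at C7 and not C5 (secured by the fully substituted C5 terminus flanked by quaternary C4 and C10).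

**Step 11**
Reactants: 16 methyl 2-(dimethoxyphosphoryl)-2-[(2R,4aS,7S,8R)-4a,8-dimethyl-7-{[(2Z)-2-methylbut-2-enoyl]oxy}-8-[(triethylsilyl)oxy]-2,3,4,4a,5,6,7,8-octahydronaphthalen-2-yl]acetate
Product: 17 methyl 2-[(2R,4aS,7S,8R)-4a,8-dimethyl-7-{[(2Z)-2-methylbut-2-enoyl]oxy}-8-[(triethylsilyl)oxy]-2,3,4,4a,5,6,7,8-octahydronaphthalen-2-yl]prop-2-enoate
Conditions: K2CO3, 37% aq. CH2O, THF, rt → 40 °C
Reagents that add atoms: formaldehyde C=O
Why: The Horner–Wadsworth–Emmons olefination of the α-substituted phosphonoacetate with formaldehyde under mild carbonate conditions should turn the epimeric C11 centre into the acrylate without touching C7.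

**Step 12**
Reactants: 17 methyl 2-[(2R,4aS,7S,8R)-4a,8-dimethyl-7-{[(2Z)-2-methylbut-2-enoyl]oxy}-8-[(triethylsilyl)oxy]-2,3,4,4a,5,6,7,8-octahydronaphthalen-2-yl]prop-2-enoate
Product: 18 methyl 2-[(2R,4aS,7S,8R)-8-hydroxy-4a,8-dimethyl-7-{[(2Z)-2-methylbut-2-enoyl]oxy}-2,3,4,4a,5,6,7,8-octahydronaphthalen-2-yl]prop-2-enoate (CNP0283268.1)
Conditions: HF·pyridine, pyridine, THF, 0 °C → rt
Reagents that add atoms: none
Why: Fluoride-mediated desilylation under pyridine buffering should free the tertiary alcohol under conditions too mild to ionize the allylic carbinol or to isomerize the angelate or the skipped diene.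

**Compound list**
1 | ethyl 4-methylpent-4-enoate | C=C(C)CCC(=O)OCC | starting material
2 | ethyl 2-(triphenylphosphoranylidene)propanoate | CCOC(=O)C(C)=P(c1ccccc1)(c1ccccc1)c1ccccc1 | starting material
3 | 4-methylpent-4-enal | C=C(C)CCC=O | intermediate
4 | ethyl (2E)-2,6-dimethylhepta-2,6-dienoate | C=C(C)CC/C=C(\C)C(=O)OCC | intermediate
5 | (2E)-2,6-dimethylhepta-2,6-dien-1-ol | C=C(C)CC/C=C(\C)CO | intermediate
6 | [(2R,3R)-2-methyl-3-(3-methylbut-3-en-1-yl)oxiran-2-yl]methanol | C=C(C)CC[C@H]1O[C@@]1(CO)C | intermediate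
7 | angelic acid, (2Z)-2-methylbut-2-enoic acid | C/C=C(/C)C(=O)O | starting material
8 | (2R,3S)-1,2-dihydroxy-2,6-dimethylhept-6-en-3-yl (2Z)-2-methylbut-2-enoate | C=C(C)CC[C@H](OC(=O)/C(C)=C\C)[C@](CO)(C)O | intermediate
9 | (2S,3S)-2-hydroxy-2,6-dimethyl-1-oxohept-6-en-3-yl (2Z)-2-methylbut-2-enoate | C=C(C)CC[C@H](OC(=O)/C(C)=C\C)[C@](C=O)(C)O | intermediate
10 | (2S,3S)-2,6-dimethyl-1-oxo-2-[(triethylsilyl)oxy]hept-6-en-3-yl (2Z)-2-methylbut-2-enoate | C=C(C)CC[C@H](OC(=O)/C(C)=C\C)[C@](C=O)(C)O[Si](CC)(CC)CC | intermediate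
11 | allyl bromide | C=CCBr | starting material
12 | (5S,6R)-7-hydroxy-2,6-dimethyl-6-[(triethylsilyl)oxy]deca-1,9-dien-5-yl (2Z)-2-methylbut-2-enoate, both C7 epimers | C=C(C)CC[C@H](OC(=O)/C(C)=C\C)[C@](C(O)CC=C)(C)O[Si](CC)(CC)CC | intermediate
13 | (5S,6S)-2,6-dimethyl-7-oxo-6-[(triethylsilyl)oxy]deca-1,9-dien-5-yl (2Z)-2-methylbut-2-enoate | C=C(C)CC[C@H](OC(=O)/C(C)=C\C)[C@](C(=O)CC=C)(C)O[Si](CC)(CC)CC | intermediate
14 | (5S,6S,7Z)-2,6-dimethyl-6-[(triethylsilyl)oxy]-7-{[(trifluoromethyl)sulfonyl]oxy}deca-1,7,9-trien-5-yl (2Z)-2-methylbut-2-enoate | C=C(C)CC[C@H](OC(=O)/C(C)=C\C)[C@](/C(OS(=O)(=O)C(F)(F)F)=C/C=C)(C)O[Si](CC)(CC)CC | intermediate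
15 | trimethyl phosphonoacetate | COC(=O)CP(=O)(OC)OC | starting material
16 | methyl 2-(dimethoxyphosphoryl)-2-[(2R,4aS,7S,8R)-4a,8-dimethyl-7-{[(2Z)-2-methylbut-2-enoyl]oxy}-8-[(triethylsilyl)oxy]-2,3,4,4a,5,6,7,8-octahydronaphthalen-2-yl]acetate, both epimers at the phosphonate carbon | COC(=O)C([C@H]1C=C2[C@](C)(CC[C@H](OC(=O)/C(C)=C\C)[C@]2(C)O[Si](CC)(CC)CC)CC1)P(=O)(OC)OC | intermediate
17 | methyl 2-[(2R,4aS,7S,8R)-4a,8-dimethyl-7-{[(2Z)-2-methylbut-2-enoyl]oxy}-8-[(triethylsilyl)oxy]-2,3,4,4a,5,6,7,8-octahydronaphthalen-2-yl]prop-2-enoate | C=C(C(=O)OC)[C@H]1C=C2[C@](C)(CC[C@H](OC(=O)/C(C)=C\C)[C@]2(C)O[Si](CC)(CC)CC)CC1 | intermediate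
18 | methyl 2-[(2R,4aS,7S,8R)-8-hydroxy-4a,8-dimethyl-7-{[(2Z)-2-methylbut-2-enoyl]oxy}-2,3,4,4a,5,6,7,8-octahydronaphthalen-2-yl]prop-2-enoate | C=C(C(=O)OC)[C@H]1C=C2[C@](C)(CC[C@H](OC(=O)/C(C)=C\C)[C@]2(C)O)CC1 | target

**Totals.** Total step count: 12. Longest linear sequence: 12 steps (1 → 18).

**Steps most likely to fail**

Step 10 (Proposed new method). The neopentyl alkylpalladium may add to the internal diene carbon C7 (5-exo) instead of C8, or be intercepted before the second insertion. The ligand may also fail to override the substrate bias at C10, giving poor facial selectivity in the first insertion. The fallback uses known chemistry only and forms the same two bonds by an intramolecular Diels–Alder reaction. It sets out from 10: Wittig olefination with 1-(triphenylphosphoranylidene)propan-2-one should give the (E)-enone F1. Et3SiOTf/Et3N would convert it into the 2-silyloxytriene F2. Heating in toluene (190 °C, sealed tube, BHT) should close rings A and B to the bicyclic silyl enol ether F3, as ring-fusion epimers at C5. Saegusa–Ito oxidation with Pd(OAc)2 in MeCN would erase C5 and give the enone F4, at which stage any C10 epimer would be separated. Luche reduction (NaBH4, CeCl3·7H2O, MeOH, −78 °C), with hydride entering anti to the C10 methyl, should give the allylic alcohol F5. ClCO2Me/pyridine would give the methyl carbonate F6. Tsuji–Trost alkylation with 15 and Pd(PPh3)4 in THF, with net retention and attack at C7, comes back to the route at 16.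

Step 4. The epoxide opening may leak to C4, isopropoxide may be transferred in place of the acid, or the angelate may migrate to the primary hydroxyl. The fallback changes the carbon that is inverted. It sets out from 5: Sharpless epoxidation with L-(+)-diethyl tartrate should give the enantiomeric epoxy alcohol F7. TBSCl/imidazole would give the silyl ether F8. Acid-catalysed hydrolysis (cat. HClO4, THF/H2O, 0 °C) opens the tertiary carbon C4 with inversion to the diol F9. Yamaguchi esterification of the secondary hydroxyl with 7 (2,4,6-trichlorobenzoyl chloride, Et3N, toluene) would give the angelate F10. HF·pyridine then removes the silyl group and comes back to the route at 8.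

Step 5. The unprotected α-hydroxy aldehyde may oligomerize through hemiacetals, or the acyl group may migrate during oxidation and isolation. The fallback protects before oxidizing. It sets out from 8: Et3SiOTf/2,6-lutidine would give the bis(triethylsilyl) ether F11. Swern conditions ((COCl)2, DMSO, CH2Cl2, −78 → −30 °C, then Et3N) cleave the primary silyl ether selectively and oxidize it in the same flask, which comes back to the route at 10 and bypasses 9.

**Further compounds**
F1 | step 10 | (5S,6R,7E)-2,6-dimethyl-9-oxo-6-[(triethylsilyl)oxy]deca-1,7-dien-5-yl (2Z)-2-methylbut-2-enoate | C=C(C)CC[C@H](OC(=O)/C(C)=C\C)[C@](/C=C/C(C)=O)(C)O[Si](CC)(CC)CC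
F2 | step 10 | (5S,6R,7E)-2,6-dimethyl-6,9-bis[(triethylsilyl)oxy]deca-1,7,9-trien-5-yl (2Z)-2-methylbut-2-enoate | C=C(C)CC[C@H](OC(=O)/C(C)=C\C)[C@](/C=C/C(=C)O[Si](CC)(CC)CC)(C)O[Si](CC)(CC)CC
F3 | step 10 | (4aR,7S,8R)-4a,8-dimethyl-2,8-bis[(triethylsilyl)oxy]-3,4,4a,5,6,7,8,8a-octahydronaphthalen-7-yl (2Z)-2-methylbut-2-enoate, both C8a epimers | CC[Si](CC)(CC)OC1=CC2[C@](C)(CC[C@H](OC(=O)/C(C)=C\C)[C@]2(C)O[Si](CC)(CC)CC)CC1
F4 | step 10 | (4aR,7S,8R)-4a,8-dimethyl-2-oxo-8-[(triethylsilyl)oxy]-2,3,4,4a,5,6,7,8-octahydronaphthalen-7-yl (2Z)-2-methylbut-2-enoate | O=C1C=C2[C@](C)(CC[C@H](OC(=O)/C(C)=C\C)[C@]2(C)O[Si](CC)(CC)CC)CC1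
F5 | step 10 | (2R,4aS,7S,8R)-2-hydroxy-4a,8-dimethyl-8-[(triethylsilyl)oxy]-2,3,4,4a,5,6,7,8-octahydronaphthalen-7-yl (2Z)-2-methylbut-2-enoate | O[C@H]1C=C2[C@](C)(CC[C@H](OC(=O)/C(C)=C\C)[C@]2(C)O[Si](CC)(CC)CC)CC1
F6 | step 10 | (2R,4aS,7S,8R)-2-[(methoxycarbonyl)oxy]-4a,8-dimethyl-8-[(triethylsilyl)oxy]-2,3,4,4a,5,6,7,8-octahydronaphthalen-7-yl (2Z)-2-methylbut-2-enoate | COC(=O)O[C@H]1C=C2[C@](C)(CC[C@H](OC(=O)/C(C)=C\C)[C@]2(C)O[Si](CC)(CC)CC)CC1
F7 | step 4 | [(2S,3S)-2-methyl-3-(3-methylbut-3-en-1-yl)oxiran-2-yl]methanol | C=C(C)CC[C@@H]1O[C@]1(CO)C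
F8 | step 4 | tert-butyl(dimethyl){[(2S,3S)-2-methyl-3-(3-methylbut-3-en-1-yl)oxiran-2-yl]methoxy}silane | C=C(C)CC[C@@H]1O[C@]1(CO[Si](C)(C)C(C)(C)C)C
F9 | step 4 | (2R,3S)-1-[(tert-butyldimethylsilyl)oxy]-2,6-dimethylhept-6-ene-2,3-diol | C=C(C)CC[C@H](O)[C@](CO[Si](C)(C)C(C)(C)C)(C)O
F10 | step 4 | (2R,3S)-1-[(tert-butyldimethylsilyl)oxy]-2-hydroxy-2,6-dimethylhept-6-en-3-yl (2Z)-2-methylbut-2-enoate | C=C(C)CC[C@H](OC(=O)/C(C)=C\C)[C@](CO[Si](C)(C)C(C)(C)C)(C)O
F11 | step 5 | (2R,3S)-2,6-dimethyl-1,2-bis[(triethylsilyl)oxy]hept-6-en-3-yl (2Z)-2-methylbut-2-enoate | C=C(C)CC[C@H](OC(=O)/C(C)=C\C)[C@](CO[Si](CC)(CC)CC)(C)O[Si](CC)(CC)CC
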